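| flask | left-handed substrate | right-handed substrate | coupling partner | free catalyst | impurity | remark | time |
|---|---|---|---|---|---|---|---|
| spring | 0.65 M | 0.65 M | 1.3 M | 3 mM | 9.9 mM | run made earlier |  |
| dawn | 0.65 M | 0.65 M | 1.3 M | 19 mM | 9.9 mM | run made earlier |  |
| alpha | 0.65 M | 0.65 M | 1.30 M | 23 mM | 9.9 mM |  | 3.0 min |
| epsilon | 0.65 M | 0.65 M | 1.30 M | 6.0 mM | 9.9 mM |  | 3.0 min |

| run | time / s | right-handed substrate / % | left-handed substrate / % | left-handed product / % |
|---|---|---|---|---|
| spring | 10.0 | 49.5 | 49.8 | 0 |
| spring | 12.0 | 49.2 | 49.1 | 0 |
| spring | 15.0 | 49.7 | 50.7 | 0.4 |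
| spring | 25.0 | 49.1 | 49.0 | 0 |
| spring | 40.0 | 50.1 | 49.1 | 0.4 |
| spring | 60.0 | 50.3 | 50.4 | 0 |
| spring | 90.0 | 50.2 | 49.3 | 1.5 |
| dawn | 10.0 | 51.0 | 45.6 | 4.7 |
| dawn | 12.0 | 49.5 | 45.0 | 5.2 |
| dawn | 15.0 | 49.9 | 43.2 | 5.9 |
| dawn | 25.0 | 49.9 | 40.6 | 9.0 |
| dawn | 40.0 | 49.4 | 36.1 | 14.5 |
| dawn | 60.0 | 49.0 | 32.0 | 18.3 |
| dawn | 90.0 | 49.0 | 26.5 | 23.4 |

(standard deviation of a reading: 0.5 percentage points)

- free catalyst is single-handed; left-handed substrate and right-handed substrate are mirror images of each other, charged as a racemate, each of them at the stated concentration
- what was read earlier has a scatter of 0.5 percentage points, one standard deviation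
- candidate steps: coupling partner + free catalyst + right-handed substrate -> free catalyst + right-handed product; coupling partner -> decomposed reagent; coupling partner + free catalyst + left-handed substrate -> free catalyst + left-handed product; free catalyst + impurity -> spent catalyst
- an excess is the difference of the two amounts in percent of their sum
- an excess is below zero if the other one leads

- which one finishes higher in excess of right-handed substrate over left-handed substrate among what is left of the two ("neither" within 2 percentage points) (alpha / epsilon / neither)
- excess of right-handed substrate over left-handed substrate among what is left of the two at the end, alpha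
- excess of right-handed substrate over left-handed substrate among what is left of the two at the end, epsilon

**Early readings.** At early times the spring run stands flat: at 90.0 s its excess of right-handed over left-handed substrate reads 0.905%, with readings scattered by 0.5 percentage points. Between 10.0 s and 90.0 s, the dawn run's left-handed substrate falls from 45.6% to 26.5%.

**Main step.** I start with the left-handed coupling as the one step. Coupling partner is charged at twice the left-handed substrate and falls one for one with it. With right-handed substrate held unmoved, integration gives the excess E = 1 − exp(−t/2τ), where t is the time and τ the pseudo-first-order time of left-handed substrate at charged partner. I read τ = 125 s from the dawn run. Scaling τ by charged catalyst gives alpha 58.2%, but it also gives the spring run 5.52%, against the 0.905% read.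

**Adding impurity.** I let impurity take free catalyst one for one. Alpha then has 13.1 mM above its impurity: this live margin m, charged free catalyst minus charged impurity, replaces the charge in scaling τ. The dawn run's margin is 9.10 mM and the spring run's is −6.90 mM, which fits its flat readings. Alpha's E becomes 64.5%. Epsilon's margin is −3.90 mM, so I expect the spring run's behaviour and an excess near zero.

**The rest.** Whatever partner decomposition the dawn run had up to its last reading lies inside τ. Its right-handed substrate reads 51.0% first and 49.0% last, with a scatter of 0.5 points, a fall I leave out here, knowing that any loss lowers E.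

**The forecast.** It names alpha, with 62% for alpha, against my 64.5%, and 1.8% for epsilon, where “the catalyst is fully poisoned within seconds”.

**The flask.** The result is alpha, with 61.5% for alpha and 0.0829% for epsilon.

    coupling partner + free catalyst + right-handed substrate → free catalyst + right-handed product (k = 0.0340 M⁻² s⁻¹)
    coupling partner → decomposed reagent (k = 0.00110 s⁻¹)
    coupling partner + free catalyst + left-handed substrate → free catalyst + left-handed product (k = 0.760 M⁻² s⁻¹)
    free catalyst + impurity → spent catalyst (k = 530 M⁻¹ s⁻¹)

**Poison first.** In epsilon at charged amounts, impurity removes free catalyst on a time of 0.191 s, far shorter than the 169 s pseudo-first-order time of its left-handed substrate at charged partner and charged catalyst. At the end alpha holds 13.1 mM of free catalyst against m = 13.1 mM, and epsilon holds 3.90 mM of impurity against m = −3.90 mM. Epsilon with 0.0040 M of impurity has m = 2.00 mM, for which the rule gives 14.6%; the simulated flask gives 14.2%.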